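## The problem

The target 35 is a trans-fused 3a,4,5,7a-tetrahydro-1H-indene. A cyclopentene (C1, C2, C3, C3a, C7a; C2=C3 with ethyl on C3) shares the C3a–C7a bond with a cyclohexene (C4 to C7; C6=C7 with methyl on C7). There are five stereocentres: C1 (methyl), C7a and C3a on the small ring, and the adjacent quaternary carbons C4 (methyl, CO2H) and C5 (ethyl, (1E,3E)-4-phenylbuta-1,3-dienyl) on the large ring. H3a and H7a are trans, the C1 methyl is trans to C7 and cis to C4, and the carboxyl group, the dienyl group and H3a lie on one face. C1 and C7a are neighbouring tertiary centres that can be set in an open chain and can then steer C3a when the five-membered ring closes. C4 and C5 are beyond their direct reach and need a relay, most simply a temporary stereocentre at C7, and the bond between these two fully substituted carbons is best made intramolecularly and stereospecifically. The phenyl-diene does not tolerate acid, electrophiles or radicals for long, the two trisubstituted ring alkenes flank a strained trans ring fusion and could migrate under acid, and the carboxyl group on its doubly neopentyl carbon should be set free without an ester hydrolysis. The feature that opens the route is that C3, the ethyl-bearing alkene carbon, is bonded to C3a, and that C3a is β to the carboxyl carbon by way of C4. An open chain that holds C1 and C7a, ends in a (Z)-alkenyl iodide at C3 and carries a C3a=C4 enoate can therefore close the cyclopentene by forming C3–C3a with the C2=C3 alkene already in place.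

## Retrosynthesis

**35 to lactone 32.** The C4–C5 bond is cut and C7 is joined to the carboxyl oxygen, which leads back to the δ-lactone 32 and its silyl ketene acetal 33. An enolate alkylation or conjugate addition would have to join two fully substituted carbons without a template, and cutting C5–C6 or C6–C7 would leave the quaternary pair to be built in an open chain. The [3,3] shift makes both centres at once inside a ring and ends with the free acid. The precursor has one ring less and no quaternary carbon. The forward step needs the alkenyl group on C7 cis to H7a and an E alkene (dienyl trans to C7), so that C5 adds to the correct face of C4 with the dienyl group cis to the carboxyl. Carrying the whole dienyl group avoids a late hydroxy acid that would close to a γ-lactone.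

**32 to enone 30.** The C7–methyl bond and the lactone C–O bond are cut. The methyl group is put in last because a nucleophile should approach the C7 carbonyl past the small C1 methyl, not past the branched C3a side chain. Adding the alkenyl group to a methyl ketone would therefore give the wrong C7 epimer, whereas adding methyl to the alkenyl ketone 30 gives the right one. The tertiary alkoxide 31 closes onto the ester by itself.

**30 to aldehyde 23 and iodide 27.** The C6–C7 bond is cut. A chromium-mediated coupling of 27 with 23 gives alcohol 29, which is oxidised to 30. The geometry of the future C5=C6 alkene is fixed beforehand in 27. That iodide comes from dienyne 25 by syn addition of ethylcopper and iodination, and 25 comes from the commercial dienal 24.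

**23 to cyclopentene ester 20.** The C4 methyl is removed (enolate methylation of 20 to 22) and the aldehyde is masked as its diethyl acetal. The acetal makes C7a a non-acidic centre during ring closure and keeps C7 at the aldehyde oxidation level.

**20 to the open chain 19.** The C3–C3a bond is cut. This is the cut that the C3/C3a/C4 pattern invites: 19 has no ring and only the two stereocentres C1 and C7a, and the ring closure sets C3a and leaves the alkene at C2=C3. The forward step needs 5-exo closure of a (Z)-alkenyl metal onto the enoate with the acetate arm trans to the acetal group.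

**19 to ester 9.** The C3a=C4 alkene is cut (ester 16 reduced to aldehyde 18, then ylide 17) and so is the C2=C3 alkene (aldehyde 11 with the iodo ylide 15 from phosphonium salt 12). Aldehyde 11 comes from ozonolysis of the propenyl group of 9. The iodoalkene is made first so that ozone never meets the enoate.

**9 to ester 5.** The C1–C7a bond is cut by an ester-enolate Claisen shift of 5 (by way of 6 and 7 to acid 8, then methyl ester 9). One step sets both centres, and the chirality comes from the carbinol carbon of the allylic alcohol 2. The forward step needs the (Z)-silyl ketene acetal and a chair transition state.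

**5 to commercial materials.** Ester 5 is made from alcohol 2, obtained by enzymatic resolution of racemic 1, and acid 4, obtained from the commercial ester 3.

## Roads not taken

**Alternative 1:** Pauson–Khand annulation. The cut removes C3a–C7a, C1–C2 and C2–C3 and leads to the 1,7-enyne A1, whose Z-alkene tether already holds C4 and C5. With Co2(CO)8 it would give the bicyclic C2 enone A2, closing both rings in one step.
- Merits: three bonds and two rings at once, and the C1/C7a relationship follows from the E-propenyl group.
- Weak points: the vicinal quaternary pair must first be made in an open chain, which is the hardest problem of the target and is only moved. The alkene partner is the internal end of a conjugated diene, and a six-membered ring must form. A2 carries a C2 carbonyl and a C3=C3a alkene, so the ketone must be removed and the alkene shifted, with C3a set trans to C7a against the strain of the ring fusion.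
- Comparison: this road is more convergent in ring formation. The chosen plan sets against it that the alkene is formed at C2=C3 directly, that C3a is fixed during ring closure by C1 and C7a, and that the quaternary pair is made late on a rigid template.

**Alternative 2:** Heck cyclisation. The cut is C5–C6. The (Z)-alkenyl iodide A3 would add zerovalent palladium, close the six-membered ring onto the trisubstituted C5=C1' alkene and lose a β-hydride to give the diene in the methyl ester A4.
- Merits: catalytic; C5 and the diene are made together; no temporary stereocentre at C7; the diene appears only at the end.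
- Weak points: C4 must already be quaternary and correctly configured next to C3a. The insertion makes a quaternary carbon next to a quaternary carbon, and its facial selectivity rests on C4 alone. Palladium hydride can move the double bonds. A4 is a methyl ester on a doubly neopentyl carbon, which is hard to cleave.
- Comparison: in precedent for making a quaternary centre and in needing no C7 relay, this road is at least as good. The chosen plan sets against it that C4 and C5 are formed together with their relative configuration fixed by ring and alkene geometry, and that the acid is obtained free.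

**Alternative 3:** Lactone-enolate Claisen as the organising step. The cut is C4–C5, from the silyloxymethyl lactone A5 to the acid A6.
- Merits: the chosen plan uses the same rearrangement in its last step, so in how the quaternary pair is made the two are equal. A5 is the more robust substrate, because its alkenyl group is not a polyene that can ionise.
- Weak points: as a strategy it gives no answer for the cyclopentene and its three stereocentres. After A6 the diene still has to be built by desilylation, oxidation and olefination on a hydroxy acid that is set up to close to a γ-lactone.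
- Comparison: the chosen plan supplies the cyclopentene by the nickel cyclisation and lets the rearrangement end the synthesis. The robustness of the silyloxymethyl series is kept as a fallback.

Key step: step 9

Remark: atoms are numbered as in the target throughout. C4 (from step 10) and C7 (from step 14) are carried as mixtures, because C4 is enolised again in step 17 and C7 is oxidised in step 15.

## Route

Step 1
Reactants: 1 (3E)-pent-3-en-2-ol (racemic)
Product: 2 (2S,3E)-pent-3-en-2-ol
Conditions: Candida antarctica lipase B (immobilised), vinyl acetate (0.6 equiv), hexane, rt, to about half conversion; separation from the acetate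
Reagents that add atoms: none
Why: Lipase-catalysed kinetic resolution by transesterification; the enzyme acylates the (R)-alcohol much faster, so the alcohol left over should be the (S)-enantiomer.

Step 2
Reactants: 3 ethyl 3,3-diethoxypropanoate
Product: 4 3,3-diethoxypropanoic acid
Conditions: NaOH, EtOH–H2O, rt; then HCl to pH 4, 0 °C, extraction
Reagents that add atoms: sodium hydroxide, [Na+].[OH-]
Why: Ester saponification; the acetal is stable to base, and the acid is liberated cold at pH 4 and used at once so that the acetal survives.

Step 3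
Reactants: 2 (2S,3E)-pent-3-en-2-ol, 4 3,3-diethoxypropanoic acid
Product: 5 (2S,3E)-pent-3-en-2-yl 3,3-diethoxypropanoate
Conditions: dicyclohexylcarbodiimide, 4-(dimethylamino)pyridine (cat.), CH2Cl2, 0 °C to rt
Reagents that add atoms: none
Why: Steglich esterification; the neutral carbodiimide coupling acylates the oxygen of the secondary allylic alcohol, so the carbinol centre and the acetal should stay untouched.

Step 4
Reactants: 5 (2S,3E)-pent-3-en-2-yl 3,3-diethoxypropanoate
Product: 8 (2R,3R,4E)-2-(diethoxymethyl)-3-methylhex-4-enoic acid, via (Z)-silyl ketene acetal 6 (not isolated), via trimethylsilyl ester 7 (not isolated)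
Conditions: Me3SiCl, LiN(iPr)2, THF–DMPU, −78 °C (silylation in situ); rt to 45 °C; aq. NaOH, then citric acid to pH 4
Reagents that add atoms: none
Why: Ireland–Claisen rearrangement; enolisation in the presence of the silyl chloride and DMPU should give the (Z)-ketene acetal (diethoxymethyl cis to OSi) before ethoxide can be lost. A chair transition state with the carbinol methyl, the C1 methyl and the diethoxymethyl group all equatorial passes the (S)-carbinol chirality on to C1 and C7a and gives the E-propenyl group.

Step 5
Reactants: 8 (2R,3R,4E)-2-(diethoxymethyl)-3-methylhex-4-enoic acid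
Product: 9 methyl (2R,3R,4E)-2-(diethoxymethyl)-3-methylhex-4-enoate
Conditions: MeI, K2CO3, DMF, rt
Reagents that add atoms: iodomethane, CI
Why: SN2 O-alkylation of the carboxylate; K2CO3 at room temperature should not enolise the ester, so C7a is safe.

Step 6
Reactants: 9 methyl (2R,3R,4E)-2-(diethoxymethyl)-3-methylhex-4-enoate
Product: 11 methyl (2R,3S)-2-(diethoxymethyl)-3-methyl-4-oxobutanoate, via ozonide 10 (not isolated)
Conditions: O3, CH2Cl2, −78 °C (indicator dye for the end point); PPh3, −78 °C to rt
Reagents that add atoms: ozone, [O-][O+]=O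
Why: Ozonolysis with reductive work-up cleaves the only alkene to the C2 aldehyde; stopping at the dye end point keeps ozone from oxidising the acetal C–H, and the aldehyde is used crude to protect C1.

Step 7
Reactants: 11 methyl (2R,3S)-2-(diethoxymethyl)-3-methyl-4-oxobutanoate, 12 propyltriphenylphosphonium bromide
Product: 16 methyl (2R,3S,4Z)-2-(diethoxymethyl)-5-iodo-3-methylhept-4-enoate, via propylidene ylide 13 (not isolated), via iodophosphonium iodide 14 (not isolated), via iodo ylide 15 (not isolated)
Conditions: 12, n-BuLi, THF, 0 °C to rt; I2, −78 °C; NaN(SiMe3)2, −78 to −20 °C; then 11, −78 °C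
Reagents that add atoms: iodine, II
Why: Stork–Zhao-type Wittig olefination with an α-iodo ylide; kinetic addition at low temperature should place iodine cis to the alkyl chain and give the (Z)-iodoalkene that ring closure needs. The ylide reacts with the aldehyde much faster than it can enolise the ester or epimerise C1.

Step 8
Reactants: 16 methyl (2R,3S,4Z)-2-(diethoxymethyl)-5-iodo-3-methylhept-4-enoate, 17 methyl (triphenylphosphoranylidene)acetate
Product: 19 methyl (2E,4R,5S,6Z)-4-(diethoxymethyl)-7-iodo-5-methylnona-2,6-dienoate, via aldehyde 18 (not isolated)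
Conditions: iBu2AlH, CH2Cl2, −78 °C; MeOH; then 17, −78 °C to rt
Reagents that add atoms: none
Why: Partial ester reduction stops at the chelated aluminium hemiacetal, and the stabilised ylide traps the aldehyde as it is released (Wittig olefination) to give the E-enoate. The β,β-dialkoxy aldehyde, which could lose ethanol, is never isolated, and the alkenyl iodide is inert to the hydride at −78 °C.

Step 9
Reactants: 19 methyl (2E,4R,5S,6Z)-4-(diethoxymethyl)-7-iodo-5-methylnona-2,6-dienoate
Product: 20 methyl 2-[(1R,4R,5S)-5-(diethoxymethyl)-2-ethyl-4-methylcyclopent-2-en-1-yl]acetate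
Conditions: NiBr2(2,2'-bipyridine) (10 mol %), Bu4NBr, DMF, Fe anode, Ni-foam cathode, undivided cell, constant current, 50 °C; then aq. NH4Cl
Reagents that add atoms: none
Why: The cathode reduces the nickel dibromide complex to zerovalent nickel, which inserts into the C3–I bond with retention of the Z geometry; the alkenylnickel adds across the tethered enoate, and the resulting nickel enolate is protonated, the divalent nickel returning to the cathode while the iron anode supplies the counter-ions. The closest known reaction type is the nickel-catalysed electroreductive conjugate addition of alkenyl halides to electron-poor alkenes with a sacrificial anode, here run within one molecule. The cyclopentene closes 5-exo-trig by forming C3–C3a, and the C2=C3 alkene of the iodide becomes the ring alkene. The new centre C3a is controlled by C7a and C1: in the envelope-like transition state the C1 methyl and the C7a diethoxymethyl group are pseudo-equatorial and the enoate is attacked anti to the acetal. The acetate arm therefore ends trans to the C7a substituent and cis to the C1 methyl. The step needs 5-exo closure to outrun reduction or coupling of the alkenylnickel species; the Z geometry, the polarised acceptor and moderate dilution secure this. C7a carries no carbonyl group, so its hydrogen is not acidic enough to epimerise under the basic cathodic conditions.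

Step 10
Reactants: 20 methyl 2-[(1R,4R,5S)-5-(diethoxymethyl)-2-ethyl-4-methylcyclopent-2-en-1-yl]acetate
Product: 22 methyl 2-[(1S,4R,5S)-5-(diethoxymethyl)-2-ethyl-4-methylcyclopent-2-en-1-yl]propanoate (both C4 epimers), via lithium enolate 21 (not isolated)
Conditions: LiN(iPr)2, THF, −78 °C; MeI, −78 to −40 °C
Reagents that add atoms: iodomethane, CI
Why: Ester enolate alkylation; the new centre C4 forms as a mixture, which does not matter because C4 is enolised again in step 17. The branch also makes the C3a side chain bulkier for step 16.

Step 11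
Reactants: 22 methyl 2-[(1S,4R,5S)-5-(diethoxymethyl)-2-ethyl-4-methylcyclopent-2-en-1-yl]propanoate
Product: 23 methyl 2-[(1S,4R,5S)-2-ethyl-5-formyl-4-methylcyclopent-2-en-1-yl]propanoate (both C4 epimers)
Conditions: TsOH·H2O (cat.), acetone–H2O, rt
Reagents that add atoms: water, O
Why: Acid-catalysed acetal hydrolysis under mild conditions that leave the ring alkene in place; the formyl group stays trans to both neighbours, which is the more stable arrangement at C7a.

Step 12
Reactants: 24 (2E,4E)-5-phenylpenta-2,4-dienal
Product: 25 [(1E,3E)-hexa-1,3-dien-5-yn-1-yl]benzene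
Conditions: Me3SiCHN2, LiN(iPr)2, THF, −78 °C to rt
Reagents that add atoms: (trimethylsilyl)diazomethane, C[Si](C)(C)C=[N+]=[N-]
Why: Colvin rearrangement (one-carbon homologation of an aldehyde to a terminal alkyne by way of an alkylidene carbene); it avoids the methanolic base that would add to a dienal.

Step 13
Reactants: 25 [(1E,3E)-hexa-1,3-dien-5-yn-1-yl]benzene
Product: 27 [(1E,3E,5E)-5-ethyl-6-iodohexa-1,3,5-trien-1-yl]benzene, via alkenylcopper 26 (not isolated)
Conditions: EtMgBr, CuBr·SMe2, Et2O–Me2S, −45 °C; 25, −25 °C; I2, THF, −50 to 0 °C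
Reagents that add atoms: ethylmagnesium bromide, CC[Mg]Br; iodine, II
Why: syn-Carbocupration of a terminal alkyne conjugated to an alkene; ethyl goes to the internal carbon and copper to the terminal carbon on the same side. Iodinolysis with retention then gives the iodide with iodine cis to ethyl and trans to the dienyl group.

Step 14
Reactants: 23 methyl 2-[(1S,4R,5S)-2-ethyl-5-formyl-4-methylcyclopent-2-en-1-yl]propanoate, 27 [(1E,3E,5E)-5-ethyl-6-iodohexa-1,3,5-trien-1-yl]benzene
Product: 29 methyl 2-[(1S,4R,5S)-2-ethyl-5-[(2E,4E,6E)-3-ethyl-1-hydroxy-7-phenylhepta-2,4,6-trien-1-yl]-4-methylcyclopent-2-en-1-yl]propanoate (carbinol epimers), via alkenylchromium dichloride 28 (not isolated)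
Conditions: CrCl2, NiCl2 (2 mol %), DMSO, rt
Reagents that add atoms: none
Why: Nozaki–Hiyama–Kishi reaction; the alkenylchromium species forms with retention of geometry and adds only to the aldehyde, leaving the ester alone. The configuration of the new carbinol does not matter.

Step 15
Reactants: 29 methyl 2-[(1S,4R,5S)-2-ethyl-5-[(2E,4E,6E)-3-ethyl-1-hydroxy-7-phenylhepta-2,4,6-trien-1-yl]-4-methylcyclopent-2-en-1-yl]propanoate
Product: 30 methyl 2-[(1S,4R,5S)-2-ethyl-5-[(2E,4E,6E)-3-ethyl-7-phenylhepta-2,4,6-trienoyl]-4-methylcyclopent-2-en-1-yl]propanoate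
Conditions: Dess–Martin periodinane, NaHCO3, CH2Cl2, 0 °C
Reagents that add atoms: none
Why: Dess–Martin oxidation of the allylic alcohol under buffered conditions, carried out at once so that the δ-hydroxy ester does not lactonise; C7a stays in its more stable configuration.

Step 16
Reactants: 30 methyl 2-[(1S,4R,5S)-2-ethyl-5-[(2E,4E,6E)-3-ethyl-7-phenylhepta-2,4,6-trienoyl]-4-methylcyclopent-2-en-1-yl]propanoate
Product: 32 (1S,4aS,7R,7aS)-5-ethyl-1-[(1E,3E,5E)-2-ethyl-6-phenylhexa-1,3,5-trien-1-yl]-1,4,7-trimethyl-4,4a,7,7a-tetrahydrocyclopenta[c]pyran-3(1H)-one (both C4 epimers), via bromomagnesium alkoxide 31 (not isolated)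
Conditions: MeMgBr (1.1 equiv), THF, −78 °C to rt; pH 7 buffer
Reagents that add atoms: methylmagnesium bromide, C[Mg]Br
Why: Grignard 1,2-addition to the β,β-disubstituted enone, followed by lactonisation of the tertiary alkoxide onto the methyl ester. By the usual open-chain model for addition next to a stereocentre, methyl should come in anti to the C7a–C3a bond, past the C1 methyl and away from the branched C3a side chain, which puts the alkenyl group cis to H7a as step 17 requires.

Step 17
Reactants: 32 (1S,4aS,7R,7aS)-5-ethyl-1-[(1E,3E,5E)-2-ethyl-6-phenylhexa-1,3,5-trien-1-yl]-1,4,7-trimethyl-4,4a,7,7a-tetrahydrocyclopenta[c]pyran-3(1H)-one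
Product: 35 (1R,3aR,4R,5S,7aS)-3,5-diethyl-1,4,7-trimethyl-5-[(1E,3E)-4-phenylbuta-1,3-dien-1-yl]-3a,4,5,7a-tetrahydro-1H-indene-4-carboxylic acid, via silyl ketene acetal 33 (not isolated), via trimethylsilyl ester 34 (not isolated)
Conditions: Me3SiCl, Et3N, LiN(iPr)2, THF, −78 °C to rt; toluene, 90 °C; aq. citric acid
Reagents that add atoms: none
Why: Ireland–Claisen rearrangement of a lactone enolate through a ring-constrained, boat-like transition state: C5 of the alkenyl group bonds to C4 while C7–O breaks, which closes the cyclohexene and creates C6=C7. The lactone ring fixes the ketene acetal geometry, C7 fixes the face of C4, and the E alkene places the dienyl group cis to the carboxyl and the ethyl group cis to the C4 methyl. Mild acid on work-up hydrolyses the silyl ester to the free acid.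

## Compound list

1 | (3E)-pent-3-en-2-ol (racemic) | C/C=C/C(C)O | starting material
2 | (2S,3E)-pent-3-en-2-ol | C/C=C/[C@H](C)O | intermediate
3 | ethyl 3,3-diethoxypropanoate | CCOC(=O)CC(OCC)OCC | starting material
4 | 3,3-diethoxypropanoic acid | OC(=O)CC(OCC)OCC | intermediate
5 | (2S,3E)-pent-3-en-2-yl 3,3-diethoxypropanoate | C/C=C/[C@H](C)OC(=O)CC(OCC)OCC | intermediate
6 | [(1Z)-3,3-diethoxy-1-{[(2S,3E)-pent-3-en-2-yl]oxy}prop-1-en-1-yl]oxy(trimethyl)silane (not isolated) | C/C=C/[C@H](C)O/C(O[Si](C)(C)C)=C/C(OCC)OCC | intermediate
7 | trimethylsilyl (2R,3R,4E)-2-(diethoxymethyl)-3-methylhex-4-enoate (not isolated) | C/C=C/[C@@H](C)[C@H](C(OCC)OCC)C(=O)O[Si](C)(C)C | intermediate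
8 | (2R,3R,4E)-2-(diethoxymethyl)-3-methylhex-4-enoic acid | C/C=C/[C@@H](C)[C@H](C(OCC)OCC)C(O)=O | intermediate
9 | methyl (2R,3R,4E)-2-(diethoxymethyl)-3-methylhex-4-enoate | C/C=C/[C@@H](C)[C@H](C(OCC)OCC)C(=O)OC | intermediate
10 | methyl (2R,3S)-2-(diethoxymethyl)-3-(5-methyl-1,2,4-trioxolan-3-yl)butanoate (ozonide, not isolated) | CC1OOC(O1)[C@@H](C)[C@H](C(OCC)OCC)C(=O)OC | intermediate
11 | methyl (2R,3S)-2-(diethoxymethyl)-3-methyl-4-oxobutanoate | O=C[C@@H](C)[C@H](C(OCC)OCC)C(=O)OC | intermediate
12 | propyltriphenylphosphonium bromide | CCC[P+](c1ccccc1)(c1ccccc1)c1ccccc1.[Br-] | starting material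
13 | propylidenetriphenylphosphorane (not isolated) | CCC=P(c1ccccc1)(c1ccccc1)c1ccccc1 | intermediate
14 | (1-iodopropyl)triphenylphosphonium iodide (not isolated) | CCC(I)[P+](c1ccccc1)(c1ccccc1)c1ccccc1.[I-] | intermediate
15 | (1-iodopropylidene)triphenylphosphorane (not isolated) | CCC(I)=P(c1ccccc1)(c1ccccc1)c1ccccc1 | intermediate
16 | methyl (2R,3S,4Z)-2-(diethoxymethyl)-5-iodo-3-methylhept-4-enoate | I/C(CC)=C\[C@@H](C)[C@H](C(OCC)OCC)C(=O)OC | intermediate
17 | methyl (triphenylphosphoranylidene)acetate | COC(=O)C=P(c1ccccc1)(c1ccccc1)c1ccccc1 | starting material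
18 | (2S,3S,4Z)-2-(diethoxymethyl)-5-iodo-3-methylhept-4-enal (not isolated) | I/C(CC)=C\[C@@H](C)[C@H](C(OCC)OCC)C=O | intermediate
19 | methyl (2E,4R,5S,6Z)-4-(diethoxymethyl)-7-iodo-5-methylnona-2,6-dienoate | I/C(CC)=C\[C@@H](C)[C@H](C(OCC)OCC)/C=C/C(=O)OC | intermediate
20 | methyl 2-[(1R,4R,5S)-5-(diethoxymethyl)-2-ethyl-4-methylcyclopent-2-en-1-yl]acetate | CCC1=C[C@@H](C)[C@H](C(OCC)OCC)[C@H]1CC(=O)OC | intermediate
21 | lithium enolate of 20 (not isolated) | CCC1=C[C@@H](C)[C@H](C(OCC)OCC)[C@H]1C=C(OC)O[Li] | intermediate
22 | methyl 2-[(1S,4R,5S)-5-(diethoxymethyl)-2-ethyl-4-methylcyclopent-2-en-1-yl]propanoate (both C4 epimers) | CCC1=C[C@@H](C)[C@H](C(OCC)OCC)[C@H]1C(C)C(=O)OC | intermediate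
23 | methyl 2-[(1S,4R,5S)-2-ethyl-5-formyl-4-methylcyclopent-2-en-1-yl]propanoate (both C4 epimers) | CCC1=C[C@@H](C)[C@H](C=O)[C@H]1C(C)C(=O)OC | intermediate
24 | (2E,4E)-5-phenylpenta-2,4-dienal | O=C/C=C/C=C/c1ccccc1 | starting material
25 | [(1E,3E)-hexa-1,3-dien-5-yn-1-yl]benzene | C#C/C=C/C=C/c1ccccc1 | intermediate
26 | [(1E,3E,5E)-2-ethyl-6-phenylhexa-1,3,5-trien-1-yl]copper, MgBr2 complex (not isolated) | [Cu]/C=C(CC)/C=C/C=C/c1ccccc1 | intermediate
27 | [(1E,3E,5E)-5-ethyl-6-iodohexa-1,3,5-trien-1-yl]benzene | I/C=C(CC)/C=C/C=C/c1ccccc1 | intermediate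
28 | dichloro[(1E,3E,5E)-2-ethyl-6-phenylhexa-1,3,5-trien-1-yl]chromium (not isolated) | Cl[Cr](Cl)/C=C(CC)/C=C/C=C/c1ccccc1 | intermediate
29 | methyl 2-[(1S,4R,5S)-2-ethyl-5-[(2E,4E,6E)-3-ethyl-1-hydroxy-7-phenylhepta-2,4,6-trien-1-yl]-4-methylcyclopent-2-en-1-yl]propanoate (epimers at the carbinol and at C4) | CCC1=C[C@@H](C)[C@H](C(O)/C=C(CC)/C=C/C=C/c2ccccc2)[C@H]1C(C)C(=O)OC | intermediate
30 | methyl 2-[(1S,4R,5S)-2-ethyl-5-[(2E,4E,6E)-3-ethyl-7-phenylhepta-2,4,6-trienoyl]-4-methylcyclopent-2-en-1-yl]propanoate (both C4 epimers) | CCC1=C[C@@H](C)[C@H](C(=O)/C=C(CC)/C=C/C=C/c2ccccc2)[C@H]1C(C)C(=O)OC | intermediate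
31 | bromomagnesium alkoxide of methyl 2-[(1S,4R,5S)-2-ethyl-5-[(2S,3E,5E,7E)-4-ethyl-2-hydroxy-8-phenylocta-3,5,7-trien-2-yl]-4-methylcyclopent-2-en-1-yl]propanoate (not isolated) | CCC1=C[C@@H](C)[C@H]([C@](C)(O[Mg]Br)/C=C(CC)/C=C/C=C/c2ccccc2)[C@H]1C(C)C(=O)OC | intermediate
32 | (1S,4aS,7R,7aS)-5-ethyl-1-[(1E,3E,5E)-2-ethyl-6-phenylhexa-1,3,5-trien-1-yl]-1,4,7-trimethyl-4,4a,7,7a-tetrahydrocyclopenta[c]pyran-3(1H)-one (both C4 epimers) | CCC1=C[C@@H](C)[C@H]2[C@H]1C(C)C(=O)O[C@]2(C)/C=C(CC)/C=C/C=C/c1ccccc1 | intermediate
33 | trimethylsilyl ketene acetal of 32 (not isolated) | CCC1=C[C@@H](C)[C@H]2[C@H]1C(C)=C(O[Si](C)(C)C)O[C@]2(C)/C=C(CC)/C=C/C=C/c1ccccc1 | intermediate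
34 | trimethylsilyl ester of 35 (not isolated) | CCC1=C[C@@H](C)[C@@H]2C(C)=C[C@@](/C=C/C=C/c3ccccc3)(CC)[C@](C)(C(=O)O[Si](C)(C)C)[C@@H]12 | intermediate
35 | (1R,3aR,4R,5S,7aS)-3,5-diethyl-1,4,7-trimethyl-5-[(1E,3E)-4-phenylbuta-1,3-dien-1-yl]-3a,4,5,7a-tetrahydro-1H-indene-4-carboxylic acid (CNP0173090.1) | CCC1=C[C@@H](C)[C@@H]2C(C)=C[C@@](/C=C/C=C/c3ccccc3)(CC)[C@](C)(C(=O)O)[C@@H]12 | target

## Step count and least certain steps

Total: 17 steps. Longest linear sequence: 14 steps (steps 1, 3 to 11 and 14 to 17).

**Step 9 (key step).** The alkenylnickel intermediate may be reduced or coupled before it inserts, giving the deiodinated chain or dimers. Control at C3a may also fall off if the acetal group does not stay pseudo-equatorial in the closing chain. The fallback sets out from 19 and returns at 20: a tin-hydride chain reaction (Bu3SnH, azobisisobutyronitrile, benzene, 80 °C, slow addition) generates the alkenyl radical, which closes 5-exo onto the enoate under the same conformational preferences. It makes no new compound (F0).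

**Step 17.** The boat-like transition state is crowded (the C5 ethyl faces the C3a–C3 bond, and the ring fusion is trans), so the shift may be slow. Ionisation of the tertiary C7–O bond, which is allylic to a phenyl-triene, or elimination could then compete. The fallback sets out from 23 and returns at 35, building the diene after ring closure:
- 23 is coupled (CrCl2, NiCl2) with triisopropyl{[(2E)-2-ethyl-3-iodoprop-2-en-1-yl]oxy}silane F1 to give the allylic alcohol F2. F1 is made from triisopropyl(prop-2-yn-1-yloxy)silane by the ethylcopper addition and iodination of step 13.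
- Dess–Martin oxidation gives the enone F3, and MeMgBr gives the lactone F4.
- The lactone-enolate rearrangement of F4, which is not a polyenyl ester and can be heated harder, gives the silyloxymethyl acid F5.
- Bu4NF frees the hydroxy acid F6, which is kept as its carboxylate salt so that it does not close to the γ-lactone.
- Buffered Dess–Martin oxidation gives the aldehyde acid F7, and olefination with excess lithiated diethyl [(2E)-3-phenylprop-2-en-1-yl]phosphonate gives 35.

**Step 16.** Facial selectivity at C7 may be poor, because the two ring carbons that flank C7a differ only in their outer substituents; some conjugate addition is also possible. The C7 epimer of 32 cannot reach the boat-like array without working against the twist of the trans ring fusion, so it should rearrange far more slowly, but it would cost material. The fallback sets out from 23 and returns at 32 by reversing the order of the two additions, for the case that the preferred face is opposite to the one predicted. MeMgBr at −78 °C gives the carbinol F8, and Dess–Martin oxidation gives the methyl ketone F9. The alkenyllithium from 27 (t-BuLi, −78 °C, with CeCl3) is then added; it enters from the face that methyl would have taken, so the tertiary alkoxide has the other configuration and lactonises to 32.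

**Step 4.** The ester enolate may lose ethoxide before it is silylated, or the ketene acetal may form with the wrong geometry and give the C7a epimer. The fallback sets out from 2 and returns at 9 without an ester enolate that carries a β-leaving group at the Claisen stage:
- The orthoester (Johnson–Claisen) rearrangement of 2 with triethyl orthoacetate gives ethyl (3S,4E)-3-methylhex-4-enoate F10, and saponification gives the acid F11.
- F11 is joined to (4S)-4-benzyl-1,3-oxazolidin-2-one (pivaloyl chloride, Et3N; lithiated auxiliary) to give the imide F12.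
- The chlorotitanium enolate of F12 (TiCl4, iPr2NEt) reacts with triethyl orthoformate on the face away from the benzyl group to give the diethoxymethyl imide F13.
- MeOMgBr in methanol removes the auxiliary and gives 9.

## Further compounds

F0 | step 9 | none | none
F1 | step 17 | triisopropyl{[(2E)-2-ethyl-3-iodoprop-2-en-1-yl]oxy}silane | I/C=C(CC)/CO[Si](C(C)C)(C(C)C)C(C)C
F2 | step 17 | methyl 2-[(1S,4R,5S)-2-ethyl-5-[(2E)-3-ethyl-1-hydroxy-4-(triisopropylsilyloxy)but-2-en-1-yl]-4-methylcyclopent-2-en-1-yl]propanoate | CCC1=C[C@@H](C)[C@H](C(O)/C=C(CC)/CO[Si](C(C)C)(C(C)C)C(C)C)[C@H]1C(C)C(=O)OC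
F3 | step 17 | methyl 2-[(1S,4R,5S)-2-ethyl-5-[(2E)-3-ethyl-4-(triisopropylsilyloxy)but-2-enoyl]-4-methylcyclopent-2-en-1-yl]propanoate | CCC1=C[C@@H](C)[C@H](C(=O)/C=C(CC)/CO[Si](C(C)C)(C(C)C)C(C)C)[C@H]1C(C)C(=O)OC
F4 | step 17 | (1S,4aS,7R,7aS)-5-ethyl-1-[(1E)-2-(triisopropylsilyloxymethyl)but-1-en-1-yl]-1,4,7-trimethyl-4,4a,7,7a-tetrahydrocyclopenta[c]pyran-3(1H)-one | CCC1=C[C@@H](C)[C@H]2[C@H]1C(C)C(=O)O[C@]2(C)/C=C(CC)/CO[Si](C(C)C)(C(C)C)C(C)C
F5 | step 17 | 3,5-diethyl-1,4,7-trimethyl-5-(triisopropylsilyloxymethyl)-3a,4,5,7a-tetrahydro-1H-indene-4-carboxylic acid, ring stereocentres as in 35 | CCC1=C[C@@H](C)[C@@H]2C(C)=C[C@@](CO[Si](C(C)C)(C(C)C)C(C)C)(CC)[C@](C)(C(=O)O)[C@@H]12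
F6 | step 17 | 3,5-diethyl-5-(hydroxymethyl)-1,4,7-trimethyl-3a,4,5,7a-tetrahydro-1H-indene-4-carboxylic acid, ring stereocentres as in 35 | CCC1=C[C@@H](C)[C@@H]2C(C)=C[C@@](CO)(CC)[C@](C)(C(=O)O)[C@@H]12
F7 | step 17 | 3,5-diethyl-5-formyl-1,4,7-trimethyl-3a,4,5,7a-tetrahydro-1H-indene-4-carboxylic acid, ring stereocentres as in 35 | CCC1=C[C@@H](C)[C@@H]2C(C)=C[C@@](C=O)(CC)[C@](C)(C(=O)O)[C@@H]12
F8 | step 16 | methyl 2-[(1S,4R,5S)-2-ethyl-5-(1-hydroxyethyl)-4-methylcyclopent-2-en-1-yl]propanoate | CCC1=C[C@@H](C)[C@H](C(C)O)[C@H]1C(C)C(=O)OC
F9 | step 16 | methyl 2-[(1S,4R,5S)-5-acetyl-2-ethyl-4-methylcyclopent-2-en-1-yl]propanoate | CCC1=C[C@@H](C)[C@H](C(C)=O)[C@H]1C(C)C(=O)OC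
F10 | step 4 | ethyl (3S,4E)-3-methylhex-4-enoate | C/C=C/[C@@H](C)CC(=O)OCC
F11 | step 4 | (3S,4E)-3-methylhex-4-enoic acid | C/C=C/[C@@H](C)CC(O)=O
F12 | step 4 | (4S)-4-benzyl-3-[(3S,4E)-3-methylhex-4-enoyl]-1,3-oxazolidin-2-one | C/C=C/[C@@H](C)CC(=O)N1[C@@H](Cc2ccccc2)COC1=O
F13 | step 4 | (4S)-4-benzyl-3-[(2R,3R,4E)-2-(diethoxymethyl)-3-methylhex-4-enoyl]-1,3-oxazolidin-2-one | C/C=C/[C@@H](C)[C@H](C(OCC)OCC)C(=O)N1[C@@H](Cc2ccccc2)COC1=O
A1 | alternative 1 | methyl (4Z,6E)-2-(but-1-yn-1-yl)-3-{[tert-butyl(dimethyl)silyl]oxymethyl}-3-ethyl-2,5-dimethylocta-4,6-dienoate, C2 and C3 configured as C4 and C5 of 35 | CCC#C[C@@](C)(C(=O)OC)[C@@](CC)(CO[Si](C)(C)C(C)(C)C)/C=C(C)\C=C\C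
A2 | alternative 1 | methyl 5-{[tert-butyl(dimethyl)silyl]oxymethyl}-3,5-diethyl-1,4,7-trimethyl-2-oxo-2,4,5,7a-tetrahydro-1H-indene-4-carboxylate, C1, C4, C5 and C7a as in 35 | CCC1=C2[C@@](C)(C(=O)OC)[C@@](CC)(CO[Si](C)(C)C(C)(C)C)C=C(C)[C@H]2[C@H](C)C1=O
A3 | alternative 2 | methyl (3E,6E)-3-ethyl-2-{2-ethyl-5-[(1Z)-1-iodoprop-1-en-2-yl]-4-methylcyclopent-2-en-1-yl}-2-methyl-7-phenylhepta-3,6-dienoate, ring centres and C2 as C1, C7a, C3a and C4 of 35 | CCC1=C[C@@H](C)[C@H](/C(C)=C\I)[C@H]1[C@@](C)(C(=O)OC)/C(CC)=C/C/C=C/c1ccccc1
A4 | alternative 2 | methyl ester of 35 | CCC1=C[C@@H](C)[C@@H]2C(C)=C[C@@](/C=C/C=C/c3ccccc3)(CC)[C@](C)(C(=O)OC)[C@@H]12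
A5 | alternative 3 | (1S,4aS,7R,7aS)-1-[(1E)-2-({[tert-butyl(dimethyl)silyl]oxy}methyl)but-1-en-1-yl]-5-ethyl-1,4,7-trimethyl-4,4a,7,7a-tetrahydrocyclopenta[c]pyran-3(1H)-one | CCC1=C[C@@H](C)[C@H]2[C@H]1C(C)C(=O)O[C@]2(C)/C=C(CC)/CO[Si](C)(C)C(C)(C)C
A6 | alternative 3 | 5-{[tert-butyl(dimethyl)silyl]oxymethyl}-3,5-diethyl-1,4,7-trimethyl-3a,4,5,7a-tetrahydro-1H-indene-4-carboxylic acid, ring stereocentres as in 35 | CCC1=C[C@@H](C)[C@@H]2C(C)=C[C@@](CO[Si](C)(C)C(C)(C)C)(CC)[C@](C)(C(=O)O)[C@@H]12
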